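**Retrosynthetic overview**
1. Target 18 ⇒ C8–CH2–C8′ bond last: ortho-quinone methide from Mannich base 16 (the 6-methyl half) + flavan 13. 16 is made from 13 (C8 aminomethylation, C6 bromination, Pd(OAc)2/SPhos Negishi methylation), so one (S)-flavan serves both halves.
2. 13 ⇒ C2–Ph bond and the (S) centre by enantioconvergent NiCl2·glyme / Ir[dF(CF3)ppy]2(dtbbpy)PF6 decarboxylative arylation of chroman-2-carboxylic acid 10 with PhBr. The 7-OH comes from [Ir(OMe)(cod)]2-catalysed C–H borylation (Bpin carried as a masked phenol).
3. 10 ⇒ 8 by iodine/methanol aromatisation of hexahydrochromenone 7 (the carbonyl becomes 5-OMe, the enol-ether oxygen becomes O1).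
4. Key step: ring expansion of spiro-cyclopropane 3 (cyclohexane-1,3-dione + BrCH2CH2Br) with the ester-stabilised sulfonium ylide from methyl bromoacetate, cyclopropane → dihydropyran ring of 7.
5. Ring order: cyclopropane → pyran ring C (ring expansion) → aromatic ring A → phenyl ring attached → second flavan copy → methylene bridge.

Assumption: electrophiles attack 7-hydroxy-5-methoxyflavans faster at C8 than at C6 (as with 5,7-dioxygenated flavan ethers); steps 6 and 9 rely on this.

**Step 1**
Reactants: 1 cyclohexane-1,3-dione; 2 1,2-dibromoethane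
Product: 3 spiro[2.5]octane-4,8-dione
Conditions: K2CO3 (2.5 equiv), DMSO, rt
Reagents that add atoms: none
Why: Double alkylation of the 1,3-dione at carbon (intermolecular SN2, then 3-exo-tet closure of the enolate) is the standard entry to this spiro-activated cyclopropane; the O-cyclised tetrahydrobenzofuranone by-product is removed by chromatography.

**Step 2**
Reactants: 3 spiro[2.5]octane-4,8-dione; 4 methyl bromoacetate
Product: 7 methyl 5-oxo-3,4,5,6,7,8-hexahydro-2H-chromene-2-carboxylate (racemic), via sulfonium salt 5 (not isolated), via sulfonium ylide 6 (not isolated)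
Conditions: Me2S, acetone, rt; then 3, K2CO3, MeCN, 60 °C
Reagents that add atoms: none
Why: Key ring expansion: ylide 6 opens the doubly acyl-activated cyclopropane of 3 by homoconjugate SN2 attack at a ring CH2, and the released 1,3-dione enolate oxygen then displaces Me2S from the α-sulfonio ester in a 6-exo-tet closure, so the three cyclopropane carbons end up in the six-membered dihydropyran (a ylide-homologated Cloke–Wilson-type ring expansion, stepwise and ionic, not pericyclic); the new C2 centre is racemic and is deliberately erased in step 5.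

**Step 3**
Reactants: 7 methyl 5-oxo-3,4,5,6,7,8-hexahydro-2H-chromene-2-carboxylate
Product: 8 methyl 5-methoxychromane-2-carboxylate (racemic)
Conditions: I2 (2 equiv), MeOH, reflux
Reagents that add atoms: methanol, CO
Why: Iodine/methanol oxidative aromatisation of a cyclohexenone: enol-ether formation with MeOH, α-iodination and loss of two HI aromatise ring A, turning the C5 carbonyl into the 5-OMe group while the ring enol-ether oxygen stays as O1, which fixes the 5-O-methyl/7-O-free pattern without protecting groups.

**Step 4**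
Reactants: 8 methyl 5-methoxychromane-2-carboxylate
Product: 10 5-methoxy-7-(4,4,5,5-tetramethyl-1,3,2-dioxaborolan-2-yl)chromane-2-carboxylic acid (racemic), via boronate ester 9 (not isolated)
Conditions: B2pin2 (1.0 equiv), [Ir(OMe)(cod)]2 (1.5 mol %), dtbpy (3 mol %), THF, 80 °C; then LiOH, THF/H2O, rt; HCl to pH 4
Reagents that add atoms: bis(pinacolato)diboron, CC1(C)OB(OC1(C)C)B1OC(C)(C)C(C)(C)O1; lithium hydroxide, [Li+].[OH-]
Why: Sterically governed [Ir(OMe)(cod)]2/dtbpy C–H borylation takes the only arene C–H without an ortho substituent (C7; C6 lies next to OMe, C8 next to O1, and no other arene is present yet), and LiOH then saponifies the ester while the aryl–Bpin, a masked 7-OH that is inert in the next step, survives.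

**Step 5**
Reactants: 10 5-methoxy-7-(4,4,5,5-tetramethyl-1,3,2-dioxaborolan-2-yl)chromane-2-carboxylic acid; 11 bromobenzene
Product: 13 (2S)-5-methoxy-2-phenylchroman-7-ol, via aryl boronate 12 (not isolated)
Conditions: 11 (1.5 equiv), Ir[dF(CF3)ppy]2(dtbbpy)PF6 (1 mol %), NiCl2·glyme (10 mol %), chiral cyano-bis(oxazoline) ligand (12 mol %, enantiomer giving 2S), Cs2CO3, DME, blue LEDs, rt; then 30% H2O2, THF/pH 7 buffer, 0 °C
Reagents that add atoms: hydrogen peroxide, OO
Why: Proposed new method: enantioconvergent decarboxylative arylation of a cyclic α-aryloxy acid, in which excited Ir[dF(CF3)ppy]2(dtbbpy)PF6 oxidises the caesium carboxylate, loss of CO2 gives the planar O-stabilised chroman-2-yl radical (the racemic centre of 10 is erased), this radical is captured by the ligand-bound L*Ni(Ph)Br formed by oxidative addition of PhBr to zerovalent nickel, and reductive elimination from the trivalent nickel alkyl aryl complex forms C2–Ph and sets C2 as (S) under ligand control (fused arene on one side, CH2 on the other); the closest known reactions are the racemic decarboxylative arylation of α-oxy acids with the same metal pair and its enantioselective version for N-protected α-amino acids, and the aryl–Bpin, which does not transmetalate under these anhydrous single-electron conditions, is oxidised to the phenol in the second stage.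

**Step 6**
Reactants: 13 (2S)-5-methoxy-2-phenylchroman-7-ol
Product: 14 (2S)-8-[(dimethylamino)methyl]-5-methoxy-2-phenylchroman-7-ol
Conditions: Me2N=CH2+ I− (1.05 equiv), K2CO3, MeCN, 0 °C → rt
Reagents that add atoms: N,N-dimethylmethyleneiminium iodide (Eschenmoser's salt), C=[N+](C)C.[I-]
Why: Mannich-type aminomethylation (SEAr of the phenoxide with the iminium ion) at C8, the ortho position flanked by the tied-back ring oxygen and therefore more accessible than C6, which is shielded by the in-plane 5-OMe; the minor C6 isomer is separated.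

**Step 7**
Reactants: 14 (2S)-8-[(dimethylamino)methyl]-5-methoxy-2-phenylchroman-7-ol
Product: 15 (2S)-6-bromo-8-[(dimethylamino)methyl]-5-methoxy-2-phenylchroman-7-ol
Conditions: NBS (1.0 equiv), MeCN, −40 °C
Reagents that add atoms: N-bromosuccinimide, O=C1CCC(=O)N1Br
Why: Electrophilic aromatic bromination at C6, the only free position left on the strongly activated ring A, which at −40 °C outpaces oxidation of the tertiary amine or attack on the unactivated phenyl ring.

**Step 8**
Reactants: 15 (2S)-6-bromo-8-[(dimethylamino)methyl]-5-methoxy-2-phenylchroman-7-ol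
Product: 16 (2S)-8-[(dimethylamino)methyl]-5-methoxy-6-methyl-2-phenylchroman-7-ol
Conditions: MeZnCl (3.5 equiv), Pd(OAc)2 (5 mol %), SPhos (10 mol %), THF, 50 °C
Reagents that add atoms: methylzinc chloride, C[Zn]Cl
Why: Negishi cross-coupling (oxidative addition of the hindered aryl bromide to zerovalent palladium–SPhos, methyl transfer from zinc, reductive elimination) replaces Br by CH3; the phenol rides as its zinc phenoxide and 50 °C is too mild to expel Me2NH from the Mannich base.

**Step 9**
Reactants: 16 (2S)-8-[(dimethylamino)methyl]-5-methoxy-6-methyl-2-phenylchroman-7-ol; 13 (2S)-5-methoxy-2-phenylchroman-7-ol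
Product: 18 (2S)-8-{[(2S)-7-hydroxy-5-methoxy-6-methyl-2-phenylchroman-8-yl]methyl}-5-methoxy-2-phenylchroman-7-ol (CNP0114750.1), via ortho-quinone methide 17 (not isolated)
Conditions: 13 (3 equiv), toluene, 110 °C, sealed tube, Ar
Reagents that add atoms: none
Why: Thermal loss of Me2NH from the ortho-hydroxybenzylamine gives ortho-quinone methide 17, which is trapped by excess 13 at its more accessible C8 in a Friedel–Crafts-type conjugate addition (O-alkylation is reversible under these conditions), closing the C8–CH2–C8′ bridge; both C2 centres are remote and unchanged.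

**Compound list**
1 | cyclohexane-1,3-dione | O=C1CCCC(=O)C1 | starting material
2 | 1,2-dibromoethane | BrCCBr | starting material
3 | spiro[2.5]octane-4,8-dione | O=C1CCCC(=O)C12CC2 | intermediate
4 | methyl bromoacetate | COC(=O)CBr | starting material
5 | (2-methoxy-2-oxoethyl)dimethylsulfonium bromide (not isolated) | COC(=O)C[S+](C)C.[Br-] | intermediate
6 | sulfonium ylide methyl 2-(dimethylsulfonio)acetate-2-ide (not isolated) | COC(=O)[CH-][S+](C)C | intermediate
7 | methyl 5-oxo-3,4,5,6,7,8-hexahydro-2H-chromene-2-carboxylate (racemic) | COC(=O)C1CCC2=C(CCCC2=O)O1 | intermediate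
8 | methyl 5-methoxychromane-2-carboxylate (racemic) | COC(=O)C1CCc2c(OC)cccc2O1 | intermediate
9 | methyl 5-methoxy-7-(4,4,5,5-tetramethyl-1,3,2-dioxaborolan-2-yl)chromane-2-carboxylate (racemic, not isolated) | COC(=O)C1CCc2c(OC)cc(B3OC(C)(C)C(C)(C)O3)cc2O1 | intermediate
10 | 5-methoxy-7-(4,4,5,5-tetramethyl-1,3,2-dioxaborolan-2-yl)chromane-2-carboxylic acid (racemic) | OC(=O)C1CCc2c(OC)cc(B3OC(C)(C)C(C)(C)O3)cc2O1 | intermediate
11 | bromobenzene | Brc1ccccc1 | starting material
12 | 2-[(2S)-5-methoxy-2-phenylchroman-7-yl]-4,4,5,5-tetramethyl-1,3,2-dioxaborolane (not isolated) | COc1cc(B3OC(C)(C)C(C)(C)O3)cc2c1CC[C@@H](c1ccccc1)O2 | intermediate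
13 | (2S)-5-methoxy-2-phenylchroman-7-ol | COc1cc(O)cc2c1CC[C@@H](c1ccccc1)O2 | intermediate
14 | (2S)-8-[(dimethylamino)methyl]-5-methoxy-2-phenylchroman-7-ol | COc1cc(O)c(CN(C)C)c2c1CC[C@@H](c1ccccc1)O2 | intermediate
15 | (2S)-6-bromo-8-[(dimethylamino)methyl]-5-methoxy-2-phenylchroman-7-ol | COc1c(Br)c(O)c(CN(C)C)c2c1CC[C@@H](c1ccccc1)O2 | intermediate
16 | (2S)-8-[(dimethylamino)methyl]-5-methoxy-6-methyl-2-phenylchroman-7-ol | COc1c(C)c(O)c(CN(C)C)c2c1CC[C@@H](c1ccccc1)O2 | intermediate
17 | ortho-quinone methide (2S)-5-methoxy-6-methyl-8-methylidene-2-phenyl-3,4-dihydro-2H-chromen-7(8H)-one (not isolated) | COC1=C(C)C(=O)C(=C)C2=C1CC[C@@H](c1ccccc1)O2 | intermediate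
18 | (2S)-8-{[(2S)-7-hydroxy-5-methoxy-6-methyl-2-phenylchroman-8-yl]methyl}-5-methoxy-2-phenylchroman-7-ol (CNP0114750.1) | COc1cc(O)c(Cc2c(O)c(C)c(OC)c3c2O[C@H](c2ccccc2)CC3)c2c1CC[C@@H](c1ccccc1)O2 | target

**Step count and risks**
Total steps: 9. Longest linear sequence: 9 steps (1 → 18; flavan 13 is used twice, once as precursor of 16 and once as coupling partner).

Steps most likely to fail:

Step 5 (new method; the ee may be low or the electron-rich arene may interfere with the photocatalyst). Fallback by known chemistry, setting out from 10 and returning at 13: oxidative decarboxylation of 10 with Pb(OAc)4 (Cu(OAc)2 cat., pyridine, benzene, 80 °C) gives the anomeric acetate 5-methoxy-7-(4,4,5,5-tetramethyl-1,3,2-dioxaborolan-2-yl)chroman-2-yl acetate F2. H2O2/NaOH oxidises the boronate and cleaves the acetate to the lactol 5-methoxychromane-2,7-diol F3. Its open-chain aldehyde takes up phenyl from PhTi(OiPr)3 (from PhMgBr and ClTi(OiPr)3) under Ti(OiPr)4/H8-BINOL catalysis to give (R)-4-(3-hydroxy-3-phenylpropyl)-5-methoxybenzene-1,3-diol F4. Mitsunobu ring closure (PPh3, DIAD, THF, high dilution) by the ortho phenol, with inversion, returns to 13.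

Step 2 (the ring-opened zwitterion may close through carbon instead of oxygen, or the unsubstituted cyclopropane may open slowly). Fallback setting out from 3 and returning at 7, as two separate ring enlargements: 3 and ylide 6 in toluene at 80 °C, where C-alkylation closes the four-membered ring, give the spiro-cyclobutane methyl 5,9-dioxospiro[3.5]nonane-1-carboxylate F1. F1 is then opened with MgI2 (MeCN, 60 °C): iodide attacks the ester-bearing ring carbon and the enolate oxygen displaces iodide in a 6-exo closure to give 7.

Step 9 (13 may also react at C6, and the quinone methide may self-condense). Fallback with reversed roles, setting out from 13 and returning at 18: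
- NBS (MeCN, −40 °C) gives (2S)-8-bromo-5-methoxy-2-phenylchroman-7-ol F5.
- Eschenmoser's salt/K2CO3 aminomethylates the only free position to give (2S)-8-bromo-6-[(dimethylamino)methyl]-5-methoxy-2-phenylchroman-7-ol F6.
- H2, Pd/C, NaOAc, EtOH, 60 °C removes bromine and hydrogenolyses the benzylic C–N bond to give (2S)-5-methoxy-6-methyl-2-phenylchroman-7-ol F7, whose only free ring-A position is C8.
- Heating F7 with Mannich base 14 (toluene, 110 °C) generates the ortho-quinone methide (2S)-5-methoxy-8-methylidene-2-phenyl-3,4-dihydro-2H-chromen-7(8H)-one F8, which F7 traps at C8 to give 18.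

**Further compounds**
F1 | step 2 | methyl 5,9-dioxospiro[3.5]nonane-1-carboxylate | COC(=O)C1CCC12C(=O)CCCC2=O
F2 | step 5 | 5-methoxy-7-(4,4,5,5-tetramethyl-1,3,2-dioxaborolan-2-yl)chroman-2-yl acetate | CC(=O)OC1CCc2c(OC)cc(B3OC(C)(C)C(C)(C)O3)cc2O1
F3 | step 5 | 5-methoxychromane-2,7-diol | COc1cc(O)cc2c1CCC(O)O2
F4 | step 5 | (R)-4-(3-hydroxy-3-phenylpropyl)-5-methoxybenzene-1,3-diol | COc1cc(O)cc(O)c1CC[C@@H](O)c1ccccc1
F5 | step 9 | (2S)-8-bromo-5-methoxy-2-phenylchroman-7-ol | COc1cc(O)c(Br)c2c1CC[C@@H](c1ccccc1)O2
F6 | step 9 | (2S)-8-bromo-6-[(dimethylamino)methyl]-5-methoxy-2-phenylchroman-7-ol | COc1c(CN(C)C)c(O)c(Br)c2c1CC[C@@H](c1ccccc1)O2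
F7 | step 9 | (2S)-5-methoxy-6-methyl-2-phenylchroman-7-ol | COc1c(C)c(O)cc2c1CC[C@@H](c1ccccc1)O2
F8 | step 9 | (2S)-5-methoxy-8-methylidene-2-phenyl-3,4-dihydro-2H-chromen-7(8H)-one | COC1=CC(=O)C(=C)C2=C1CC[C@@H](c1ccccc1)O2
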